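**Retrosynthetic overview** (ring numbering: C1 carries the isopropenyl group, C3=C4 is Z, C7=C8 and C11=C12 are E, C10 carries the ester, C13 the hydroxyl)
1. The 14-membered ring is closed last at C2–C3 by a light-driven cerium/nickel ring-opening alkenylation of a six-membered lactol onto a tethered Z-alkenyl iodide; the expelled lactol carbon stays behind as the O13 formate.
2. The C10 ester comes from Mitsunobu inversion of a (10S)-allylic alcohol with the O-formyl (2R,3S) acid; that alcohol comes from 1,3-transposition of a C12 tertiary carbinol set by chelation-controlled ethynylation of a methyl ketone; C9–C10 is made by copper-catalysed alkynyl–allyl coupling.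
3. The keto acetal comes from ozonolysis of cis-carveol, itself from Luche reduction of (S)-carvone (C1 bought, C13 set by C1).
4. The Z,E-iodo-dienyl bromide comes from carbocupration of propyne, iodination, SeO2 oxidation and Appel bromination; the acid comes from tert-butyl (R)-3-hydroxybutanoate by Fráter–Seebach methylation and a formic-acid Mitsunobu inversion.
5. Ring order: the temporary oxane (acetal) ring is formed first (step 2); the carbocycle is formed last (step 15), as the oxane opens.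

Assumption: the SMILES is read as the (1S,3Z,7E,10R,11E,13S) ring with a (2R,3S)-3-hydroxy-2-methylbutanoyl group; the ring numbering above is used throughout.

**Step 1**
Reactants: 1 (S)-(+)-carvone, (5S)-2-methyl-5-(prop-1-en-2-yl)cyclohex-2-en-1-one
Product: 2 (1S,5S)-2-methyl-5-(prop-1-en-2-yl)cyclohex-2-en-1-ol (cis-carveol)
Conditions: NaBH4, CeCl3·7H2O, MeOH, −78 to 0 °C
Reagents that add atoms: none
Why: Luche 1,2-reduction, in which hydride adds axially to the half-chair with the isopropenyl group equatorial, so the bought C1 centre sets C13 as the cis alcohol (about 95:5).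

**Step 2**
Reactants: 2 cis-carveol
Product: 4 1-[(2S,4R)-6-methoxy-4-(prop-1-en-2-yl)oxan-2-yl]ethan-1-one, via lactol 3 (not isolated)
Conditions: O3 (1.0 equiv), CH2Cl2/MeOH, −78 °C; Me2S, −78 to 25 °C; then PPTS (cat.), MeOH, 25 °C
Reagents that add atoms: ozone, [O-][O+]=O; methanol, CO
Why: Criegee ozonolysis attacks the trisubstituted ring alkene well ahead of the 1,1-disubstituted isopropenyl group, the hydroxy aldehyde closes to the lactol, and Fischer-type acetalisation masks both the aldehyde and O13 (anomer mixture, no consequence).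

**Step 3**
Reactants: 4 keto acetal; 5 ethynylmagnesium bromide
Product: 6 (2S)-2-[(2S,4R)-6-methoxy-4-(prop-1-en-2-yl)oxan-2-yl]but-3-yn-2-ol
Conditions: 5 (3 equiv), THF/CH2Cl2, −78 to −20 °C; H2O
Reagents that add atoms: none
Why: Cram-chelate Grignard addition, in which magnesium bridges the ketone oxygen and the ring oxygen and the alkynyl group enters opposite the ring CH2, giving the (12S) tertiary carbinol under control of C13.

**Step 4**
Reactants: 7 5-bromo-2-methylpent-2-ene; 8 propyne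
Product: 12 (1Z)-1-iodo-2,6-dimethylhepta-1,5-diene, via Grignard reagent 9 (not isolated), via alkylcopper 10 (not isolated), via alkenylcopper 11 (not isolated)
Conditions: Mg, Et2O; CuBr·SMe2, Et2O/Me2S, −45 °C; propyne, −25 °C; I2, THF, −78 to 0 °C
Reagents that add atoms: iodine, [I][I]
Why: Normant carbocupration adds the alkylcopper syn across propyne with copper on the terminal carbon, and iodinolysis with retention gives the Z-iodoalkene (typically ≥98:2).

**Step 5**
Reactants: 12 Z-iodo diene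
Product: 13 (2E,6Z)-7-iodo-2,6-dimethylhepta-2,6-dien-1-ol
Conditions: SeO2 (30 mol%), t-BuOOH, salicylic acid (10 mol%), CH2Cl2, 25 °C
Reagents that add atoms: tert-butyl hydroperoxide, CC(C)(C)OO (oxygen relayed by catalytic SeO2, O=[Se]=O)
Why: Sharpless SeO2 allylic oxidation (ene reaction then [2,3]-shift) takes the E-methyl of the electron-rich gem-dimethyl alkene and leaves the deactivated iodoalkene alone.

**Step 6**
Reactants: 13 allylic alcohol
Product: 14 (2E,6Z)-1-bromo-7-iodo-2,6-dimethylhepta-2,6-diene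
Conditions: CBr4, PPh3, CH2Cl2, 0 °C
Reagents that add atoms: carbon tetrabromide, BrC(Br)(Br)Br
Why: Appel bromination is an SN2 displacement at the primary allylic carbon, so both alkene geometries are kept.

**Step 7**
Reactants: 6 alkynyl carbinol; 14 allylic bromide
Product: 15 (2S,6E,10Z)-11-iodo-2-[(2S,4R)-6-methoxy-4-(prop-1-en-2-yl)oxan-2-yl]-6,10-dimethylundeca-6,10-dien-3-yn-2-ol
Conditions: CuI (20 mol%), NaI (20 mol%), K2CO3, DMF, 25 °C
Reagents that add atoms: none
Why: Copper-acetylide alkylation (Jeffery-type alkyne–allyl halide coupling) goes SN2 at the primary allylic carbon and forms C9–C10, while the tertiary alcohol, acetal and alkenyl iodide are inert to carbonate and CuI at 25 °C.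

**Step 8**
Reactants: 15 enynol
Product: 16 (2S,3E,6E,10Z)-11-iodo-2-[(2S,4R)-6-methoxy-4-(prop-1-en-2-yl)oxan-2-yl]-6,10-dimethylundeca-3,6,10-trien-2-ol
Conditions: NaAlH2(OCH2CH2OCH3)2, THF, 0 to 25 °C; aq. KNaC4H4O6
Reagents that add atoms: none
Why: Alkoxide-directed trans-hydroalumination of the propargylic alcohol gives only the E-C10=C11 alkene, and the alkenyl iodide should survive the hydride at or below 25 °C.

**Step 9**
Reactants: 16 tertiary allylic alcohol
Product: 18 (2E,4S,6E,10Z)-11-iodo-2-[(2S,4R)-6-methoxy-4-(prop-1-en-2-yl)oxan-2-yl]-6,10-dimethylundeca-2,6,10-trien-4-ol, via silyl ether 17 (not isolated)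
Conditions: Ph3SiOReO3 (5 mol%), N,O-bis(trimethylsilyl)acetamide, Et2O, −50 to 0 °C; then K2CO3 (cat.), MeOH, 0 °C
Reagents that add atoms: none
Why: Rhenium-oxo-catalysed 1,3-transposition, in which the perrhenate ester shifts suprafacially through a chair with the C13 branch equatorial, so (12S,E) gives the (10S)-alcohol with an E-C11=C12 bond, and silylation of the secondary alcohol pulls the equilibrium over.

**Step 10**
Reactants: 19 tert-butyl (3R)-3-hydroxybutanoate
Product: 21 tert-butyl (2R,3R)-3-hydroxy-2-methylbutanoate, via dianion 20 (not isolated)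
Conditions: LiN(i-Pr)2 (2.2 equiv), THF, −78 to −20 °C; MeI, −78 to 0 °C
Reagents that add atoms: iodomethane, CI
Why: Fráter–Seebach alkylation, in which the chelated alkoxide-enolate is methylated on the face away from the C3 methyl, giving the anti (2R,3R) ester (about 95:5) under control of the bought centre.

**Step 11**
Reactants: 21 anti hydroxy ester
Product: 22 tert-butyl (2R,3S)-3-(formyloxy)-2-methylbutanoate
Conditions: HCO2H, PPh3, DIAD, THF, 0 to 25 °C
Reagents that add atoms: formic acid, OC=O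
Why: Mitsunobu reaction, in which formate displaces the activated hydroxyl with SN2 inversion at C3, converting anti to the syn (2R,3S) array and leaving a formate as protecting group.

**Step 12**
Reactants: 22 formate ester
Product: 23 (2R,3S)-3-(formyloxy)-2-methylbutanoic acid
Conditions: CF3CO2H, CH2Cl2, 0 to 25 °C
Reagents that add atoms: none
Why: Acidolysis of the tert-butyl ester by loss of the tert-butyl cation, which leaves the formate and both stereocentres untouched.

**Step 13**
Reactants: 18 (10S)-allylic alcohol; 23 acid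
Product: 24 (2E,4R,6E,10Z)-11-iodo-2-[(2S,4R)-6-methoxy-4-(prop-1-en-2-yl)oxan-2-yl]-6,10-dimethylundeca-2,6,10-trien-4-yl (2R,3S)-3-(formyloxy)-2-methylbutanoate
Conditions: PPh3, DIAD, toluene, −20 to 0 °C
Reagents that add atoms: none
Why: Mitsunobu esterification, in which the carboxylate displaces the alkoxyphosphonium at C10 with inversion to give the required (10R) ester, while SN2′ attack at the fully substituted C12 is disfavoured.

**Step 14**
Reactants: 24 methyl acetal
Product: 25 (2E,4R,6E,10Z)-2-[(2S,4R)-6-hydroxy-4-(prop-1-en-2-yl)oxan-2-yl]-11-iodo-6,10-dimethylundeca-2,6,10-trien-4-yl (2R,3S)-3-(formyloxy)-2-methylbutanoate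
Conditions: PPTS, acetone/H2O, 40 °C
Reagents that add atoms: water, O
Why: Acid-catalysed acetal hydrolysis through the oxocarbenium ion of a 2-deoxy-glycoside-type acetal is much faster than hydrolysis of the formate or the allylic ester.

**Step 15**
Reactants: 25 lactol
Product: 27 (1R,2E,4S,6S,8Z,12E)-4-hydroxy-3,9,13-trimethyl-6-(prop-1-en-2-yl)cyclotetradeca-2,8,12-trien-1-yl (2R,3S)-3-hydroxy-2-methylbutanoate (CNP0328880.1), via macrocyclic bis-formate 26 (not isolated)
Conditions: NiBr2(CH3OCH2CH2OCH3) (30 mol%), 4,4′-di-tert-butyl-2,2′-bipyridine (33 mol%), CeCl3 (15 mol%), n-Bu4NCl (45 mol%), K2HPO4 (2 equiv), MeCN, 390 nm LEDs, 25 °C, syringe-pump addition to ≤2 mM; then K2CO3 (cat.), MeOH, 0 °C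
Reagents that add atoms: none
Why: Proposed new method: a photochemical cerium/nickel deformylative ring-opening alkenylation of a lactol, in which the lactol O–H binds tetravalent cerium, 390 nm ligand-to-metal charge transfer releases the anomeric alkoxy radical, β-scission (driven by forming the O13 formate C=O) leaves C2 as a primary radical, divalent alkenylnickel (from the Z-alkenyl iodide and monovalent nickel, with trivalent cerium as the electron shuttle) captures it and reductive elimination from trivalent nickel forms C2–C3 with retention of the Z geometry and without touching a stereocentre, after which mild methanolysis removes both formates; the closest known reactions are the Suárez alkoxy-radical fragmentation of lactols to formates, cerium-photocatalysed ring opening and dehydroxymethylation of alcohols, and nickel metallaphotoredox alkyl–alkenyl coupling.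

**Compound list**
1 | (S)-(+)-carvone, (5S)-2-methyl-5-(prop-1-en-2-yl)cyclohex-2-en-1-one | C=C(C)[C@H]1CC=C(C)C(=O)C1 | starting material
2 | (1S,5S)-2-methyl-5-(prop-1-en-2-yl)cyclohex-2-en-1-ol (cis-carveol) | C=C(C)[C@H]1CC=C(C)[C@@H](O)C1 | intermediate
3 | (4R,6S)-6-acetyl-4-(prop-1-en-2-yl)oxan-2-ol (lactol form of the hydroxy keto-aldehyde, anomer mixture) | C=C(C)[C@H]1CC(O)O[C@H](C(C)=O)C1 | intermediate
4 | 1-[(2S,4R)-6-methoxy-4-(prop-1-en-2-yl)oxan-2-yl]ethan-1-one (anomer mixture) | C=C(C)[C@H]1CC(OC)O[C@H](C(C)=O)C1 | intermediate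
5 | ethynylmagnesium bromide | C#C[Mg]Br | starting material
6 | (2S)-2-[(2S,4R)-6-methoxy-4-(prop-1-en-2-yl)oxan-2-yl]but-3-yn-2-ol | C=C(C)[C@H]1CC(OC)O[C@H]([C@@](C)(O)C#C)C1 | intermediate
7 | 5-bromo-2-methylpent-2-ene | CC(C)=CCCBr | starting material
8 | propyne | CC#C | starting material
9 | (4-methylpent-3-en-1-yl)magnesium bromide | CC(C)=CCC[Mg]Br | intermediate
10 | (4-methylpent-3-en-1-yl)copper (MgBr2 complex) | CC(C)=CCC[Cu] | intermediate
11 | [(1Z)-2,6-dimethylhepta-1,5-dien-1-yl]copper | CC(C)=CCC/C(C)=C\[Cu] | intermediate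
12 | (1Z)-1-iodo-2,6-dimethylhepta-1,5-diene | CC(C)=CCC/C(C)=C\I | intermediate
13 | (2E,6Z)-7-iodo-2,6-dimethylhepta-2,6-dien-1-ol | OC/C(C)=C/CC/C(C)=C\I | intermediate
14 | (2E,6Z)-1-bromo-7-iodo-2,6-dimethylhepta-2,6-diene | BrC/C(C)=C/CC/C(C)=C\I | intermediate
15 | (2S,6E,10Z)-11-iodo-2-[(2S,4R)-6-methoxy-4-(prop-1-en-2-yl)oxan-2-yl]-6,10-dimethylundeca-6,10-dien-3-yn-2-ol | C=C(C)[C@H]1CC(OC)O[C@H]([C@@](C)(O)C#CC/C(C)=C/CC/C(C)=C\I)C1 | intermediate
16 | (2S,3E,6E,10Z)-11-iodo-2-[(2S,4R)-6-methoxy-4-(prop-1-en-2-yl)oxan-2-yl]-6,10-dimethylundeca-3,6,10-trien-2-ol | C=C(C)[C@H]1CC(OC)O[C@H]([C@@](C)(O)/C=C/C/C(C)=C/CC/C(C)=C\I)C1 | intermediate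
17 | trimethylsilyl ether of 18 (O10–SiMe3) | C=C(C)[C@H]1CC(OC)O[C@H](/C(C)=C/[C@@H](O[Si](C)(C)C)C/C(C)=C/CC/C(C)=C\I)C1 | intermediate
18 | (2E,4S,6E,10Z)-11-iodo-2-[(2S,4R)-6-methoxy-4-(prop-1-en-2-yl)oxan-2-yl]-6,10-dimethylundeca-2,6,10-trien-4-ol | C=C(C)[C@H]1CC(OC)O[C@H](/C(C)=C/[C@@H](O)C/C(C)=C/CC/C(C)=C\I)C1 | intermediate
19 | tert-butyl (3R)-3-hydroxybutanoate | C[C@@H](O)CC(=O)OC(C)(C)C | starting material
20 | dilithium alkoxide-enolate of 19 | [Li+].[Li+].C[C@@H]([O-])C=C([O-])OC(C)(C)C | intermediate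
21 | tert-butyl (2R,3R)-3-hydroxy-2-methylbutanoate | C[C@@H](O)[C@@H](C)C(=O)OC(C)(C)C | intermediate
22 | tert-butyl (2R,3S)-3-(formyloxy)-2-methylbutanoate | C[C@H](OC=O)[C@@H](C)C(=O)OC(C)(C)C | intermediate
23 | (2R,3S)-3-(formyloxy)-2-methylbutanoic acid | C[C@H](OC=O)[C@@H](C)C(=O)O | intermediate
24 | (2E,4R,6E,10Z)-11-iodo-2-[(2S,4R)-6-methoxy-4-(prop-1-en-2-yl)oxan-2-yl]-6,10-dimethylundeca-2,6,10-trien-4-yl (2R,3S)-3-(formyloxy)-2-methylbutanoate | C=C(C)[C@H]1CC(OC)O[C@H](/C(C)=C/[C@H](OC(=O)[C@H](C)[C@H](C)OC=O)C/C(C)=C/CC/C(C)=C\I)C1 | intermediate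
25 | (2E,4R,6E,10Z)-2-[(2S,4R)-6-hydroxy-4-(prop-1-en-2-yl)oxan-2-yl]-11-iodo-6,10-dimethylundeca-2,6,10-trien-4-yl (2R,3S)-3-(formyloxy)-2-methylbutanoate (anomer mixture) | C=C(C)[C@H]1CC(O)O[C@H](/C(C)=C/[C@H](OC(=O)[C@H](C)[C@H](C)OC=O)C/C(C)=C/CC/C(C)=C\I)C1 | intermediate
26 | (1R,2E,4S,6S,8Z,12E)-4-(formyloxy)-3,9,13-trimethyl-6-(prop-1-en-2-yl)cyclotetradeca-2,8,12-trien-1-yl (2R,3S)-3-(formyloxy)-2-methylbutanoate | C=C(C)[C@H]1C/C=C(/C)CC/C=C(\C)C[C@@H](OC(=O)[C@H](C)[C@H](C)OC=O)/C=C(\C)[C@@H](OC=O)C1 | intermediate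
27 | (1R,2E,4S,6S,8Z,12E)-4-hydroxy-3,9,13-trimethyl-6-(prop-1-en-2-yl)cyclotetradeca-2,8,12-trien-1-yl (2R,3S)-3-hydroxy-2-methylbutanoate | C=C(C)[C@H]1C/C=C(/C)CC/C=C(\C)C[C@@H](OC(=O)[C@H](C)[C@H](C)O)/C=C(\C)[C@@H](O)C1 | target

**Count and risks**
Total steps: 15. Longest linear sequence: 9 steps (1, 2, 3, 7, 8, 9, 13, 14, 15; the arm 4, 5, 6, 7, 8, 9, 13, 14, 15 is equally long).

Most likely to fail:

1. Step 15 (the proposed photochemical ring closure). The C2 radical can cyclise onto C11=C12 (5-exo/6-endo, estimated at about 10^4 s−1) or the chain can oligomerise before nickel captures it; the high nickel loading and slow addition are meant to counter this but are untested. Fallback with known, polar ring closure, setting out from 25 and coming back at 27: Pinnick oxidation (NaClO2, NaH2PO4, 2-methyl-2-butene) of the open hydroxy-aldehyde form gives the seco hydroxy acid F1. Et3SiOSO2CF3/2,6-lutidine with aqueous work-up gives the O13 triethylsilyl ether acid F2. Barton decarboxylative iodination (N-hydroxypyridine-2-thione, DCC, to the thiohydroxamate ester F3; then CHI3, visible light) gives the primary C2 iodide F4, since iodine transfer from concentrated CHI3 outruns the radical cyclisation. Zinc insertion (Zn, LiCl, THF) gives the alkylzinc iodide F5, which is closed by intramolecular Negishi coupling (Pd(PPh3)4, THF, high dilution) to the macrocycle F6. HCl in MeOH at 0 °C removes the silyl ether and the formate to give 27.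

2. Step 9 (rhenium-catalysed 1,3-transposition). E/Z leakage at C11=C12 or ionisation would erode C10. Fallback setting out from 15 and coming back at 18 and at 24: Meyer–Schuster rearrangement (n-Bu4NReO4, p-TsOH cat., CH2Cl2) gives the E-enone F7. Luche reduction (NaBH4, CeCl3·7H2O) gives a separable mixture of 18 and its (10R)-epimer F8, without stereocontrol at C10. 18 goes on through step 13 (inversion); F8 is esterified with 23 with retention (EDC, DMAP) and rejoins at 24, so both epimers are used.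

3. Step 2 (chemoselective ozonolysis). The isopropenyl group may compete with the ring alkene, or the allylic alcohol may give anomalous cleavage. Fallback setting out from 2 and coming back at 4: hydroxyl-directed epoxidation (VO(acac)2, t-BuOOH, CH2Cl2) gives the syn epoxy alcohol F9. TBSCl/imidazole gives the silyl ether F10, which stops periodate from also cutting the C12–C13 bond. H5IO6 (THF/H2O) cleaves the epoxide to the silyloxy keto-aldehyde F11. Camphorsulfonic acid in MeOH removes the silyl group and closes the methyl acetal 4.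

**Further compounds**
F1 | step 15 | (3R,5S,6E,8R,10E,14Z)-8-{[(2R,3S)-3-(formyloxy)-2-methylbutanoyl]oxy}-5-hydroxy-15-iodo-6,10,14-trimethyl-3-(prop-1-en-2-yl)pentadeca-6,10,14-trienoic acid | C=C(C)[C@@H](CC(=O)O)C[C@H](O)/C(C)=C/[C@H](OC(=O)[C@H](C)[C@H](C)OC=O)C/C(C)=C/CC/C(C)=C\I
F2 | step 15 | O5-triethylsilyl ether of F1 | C=C(C)[C@@H](CC(=O)O)C[C@H](O[Si](CC)(CC)CC)/C(C)=C/[C@H](OC(=O)[C@H](C)[C@H](C)OC=O)C/C(C)=C/CC/C(C)=C\I
F3 | step 15 | 2-thioxopyridin-1(2H)-yl (Barton) ester of F2 | C=C(C)[C@@H](CC(=O)ON1C=CC=CC1=S)C[C@H](O[Si](CC)(CC)CC)/C(C)=C/[C@H](OC(=O)[C@H](C)[C@H](C)OC=O)C/C(C)=C/CC/C(C)=C\I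
F4 | step 15 | primary iodide (CO2H of F2 replaced by I at C2) | C=C(C)[C@@H](CI)C[C@H](O[Si](CC)(CC)CC)/C(C)=C/[C@H](OC(=O)[C@H](C)[C@H](C)OC=O)C/C(C)=C/CC/C(C)=C\I
F5 | step 15 | alkylzinc iodide from F4 | C=C(C)[C@@H](C[Zn]I)C[C@H](O[Si](CC)(CC)CC)/C(C)=C/[C@H](OC(=O)[C@H](C)[C@H](C)OC=O)C/C(C)=C/CC/C(C)=C\I
F6 | step 15 | 13-O-triethylsilyl macrocycle with side-chain formate | C=C(C)[C@H]1C/C=C(/C)CC/C=C(\C)C[C@@H](OC(=O)[C@H](C)[C@H](C)OC=O)/C=C(\C)[C@@H](O[Si](CC)(CC)CC)C1
F7 | step 9 | (2E,6E,10Z)-11-iodo-2-[(2S,4R)-6-methoxy-4-(prop-1-en-2-yl)oxan-2-yl]-6,10-dimethylundeca-2,6,10-trien-4-one | C=C(C)[C@H]1CC(OC)O[C@H](/C(C)=C/C(=O)C/C(C)=C/CC/C(C)=C\I)C1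
F8 | step 9 | (2E,4R,6E,10Z)-11-iodo-2-[(2S,4R)-6-methoxy-4-(prop-1-en-2-yl)oxan-2-yl]-6,10-dimethylundeca-2,6,10-trien-4-ol | C=C(C)[C@H]1CC(OC)O[C@H](/C(C)=C/[C@H](O)C/C(C)=C/CC/C(C)=C\I)C1
F9 | step 2 | syn-2,3-epoxide of 2 (oxirane on the hydroxyl face), 1-methyl-4-(prop-1-en-2-yl)-7-oxabicyclo[4.1.0]heptan-2-ol | C=C(C)[C@H]1C[C@H]2O[C@@]2(C)[C@@H](O)C1
F10 | step 2 | tert-butyldimethylsilyl ether of F9 | C=C(C)[C@H]1C[C@H]2O[C@@]2(C)[C@@H](O[Si](C)(C)C(C)(C)C)C1
F11 | step 2 | (3R,5S)-5-[(tert-butyldimethylsilyl)oxy]-6-oxo-3-(prop-1-en-2-yl)heptanal | C=C(C)[C@@H](CC=O)C[C@H](O[Si](C)(C)C(C)(C)C)C(C)=O
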